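**Plan**

Germacrane numbering is used throughout: C1 ketone, C2=C3 furanone alkene with C3 on the ring oxygen, C4 with methylene C15, C5 carbinol, C6 lactone carbinol, C7, C8 ester carbon, C9, C10 with methyl C14, C11–C13 methylene lactone. Read from the SMILES, the target is 5S,6R,7R,8R,10R.

Retrosynthesis: C15 becomes a primary leaving group on C4; the lactone C6–O bond is cut to a C5/C6 epoxide and a C12 acid; the furanone O10–C3 bond is cut; then the ring bond C3–C4 is cut by a retro-[3,3] shift that restores C1–C6. Last come C1–C2 (acetylide addition) and C6–C5 (enolate alkenylation).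

Enabling feature: the C1 carbonyl, the oxygen-bearing C3 and the vicinal C5/C6 oxygens lie exactly where an oxy-Cope shift of the six-membered ring C1–C6–C7–C8–C9–C10 leaves a ketone, a new-bond terminus and an E alkene. That ring, with methyl C14 on C10 and the isopropenyl carbons C11–C13 on C7, is (R)-carvone.

Forward order: carvone ring (oxygenated at C8, then C10) → alkenyl on C6 and ethoxyethynyl on C1 → ten-membered ring by four-atom ring expansion → furanone (O10 to C3) → γ-lactone (O to C6) → C4=C15.

Stereochemistry: C7 comes from (R)-carvone. C8 is set by anti oxygenation followed by Mitsunobu inversion. C10 is set by O2 capture on the face opposite the C7/C8 substituents. C5 and C6 are set by anti addition (epoxidation, then inversion at C6) across the E alkene that the chair transition state of the ring expansion delivers.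

Key step: step 12

Remark: C1, C4 and C6 of the ring-expansion substrate, and C4 and the C2=C3 geometry of its product, do not reach the target. They are drawn as the facial preferences of steps 10–11, the chair transition state and peripheral protonation predict.

**Route**

Step 1
Reactants: 1 (R)-carvone
Product: 2 trimethylsilyl dienol ether of carvone (C1=C10/C8=C9 diene)
Conditions: MeMgBr, FeCl3 (5 mol %), Et2O, −20 °C; then Me3SiCl, Et3N, HMPA, −20 → 25 °C
Reagents that add atoms: chlorotrimethylsilane, C[Si](C)(C)Cl
Why: Iron-catalysed Grignard deprotonation of an enone removes the γ-hydrogen on C8 and gives the through-conjugated magnesium dienolate, which is O-silylated (silyl dienol ether formation) without touching C7.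

Step 2
Reactants: 2 trimethylsilyl dienol ether
Product: 4 trans-8-hydroxycarvone, via epoxy silyl enol ether 3 (not isolated)
Conditions: dimethyldioxirane (acetone), CH2Cl2, −78 → 0 °C; then AcOH, THF/H2O, 0 °C
Reagents that add atoms: dimethyldioxirane, CC1(C)OO1
Why: Vinylogous Rubottom oxidation: the electron-rich diene should be epoxidised at its terminal C8=C9 bond much faster than the isopropenyl group and on the face anti to the adjacent C7 substituent, and opening of the epoxide with loss of silicon returns the enone with the C8 hydroxyl trans to isopropenyl (any cis epimer is compound 6 and joins the route at step 5).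

Step 3
Reactants: 4 trans-8-hydroxycarvone
Product: 5 cis-8-(4-nitrobenzoyloxy)carvone
Conditions: 4-nitrobenzoic acid, PPh3, DIAD, THF, 0 → 25 °C
Reagents that add atoms: 4-nitrobenzoic acid, OC(=O)c1ccc(cc1)[N+](=O)[O-]
Why: Mitsunobu reaction: SN2 displacement of the activated secondary allylic alcohol by the carboxylate inverts C8 (the well-known case of a cyclohexanol flanked by a branched carbon), which places O8 cis to isopropenyl as the target requires.

Step 4
Reactants: 5 cis-8-(4-nitrobenzoyloxy)carvone
Product: 6 cis-8-hydroxycarvone
Conditions: K2CO3 (0.2 equiv), MeOH, 0 °C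
Reagents that add atoms: none
Why: Base-catalysed transesterification of the activated aryl ester frees the alcohol with retention at C8, and low temperature with substoichiometric base should avoid isomerisation of the γ-hydroxy enone.

Step 5
Reactants: 6 cis-8-hydroxycarvone
Product: 7 cis-8-(tert-butyldimethylsilyloxy)carvone
Conditions: t-BuMe2SiCl, imidazole, DMF, 25 °C
Reagents that add atoms: tert-butyldimethylsilyl chloride, CC(C)(C)[Si](C)(C)Cl
Why: Standard silylation of a secondary alcohol; the bulky ether adds to the shielding of the lower ring face in step 6 and survives steps 6–12.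

Step 6
Reactants: 7 cis-8-(tert-butyldimethylsilyloxy)carvone
Product: 9 α-hydroxy ketone (10-OH trans to O8 and isopropenyl), via tertiary hydroperoxide 8 (not isolated)
Conditions: Mn(dpm)3 (5 mol %; dpm = 2,2,6,6-tetramethylheptane-3,5-dionate), PhSiH3, O2 (1 atm), i-PrOH/CH2Cl2, 0 °C; then P(OEt)3, 0 → 25 °C
Reagents that add atoms: dioxygen, O=O
Why: Manganese hydride hydrogen-atom transfer to C9 of the enone (Mukaiyama-type reductive α-hydroxylation) gives the C10 α-keto radical, which should capture O2 on the face opposite the C8 silyloxy and C7 isopropenyl groups (the axial trajectory leading directly to the chair with equatorial C8–O and C10–CH3), so O10 ends trans to both; the conjugated alkene reacts ahead of the isopropenyl group and the phosphite reduces the hydroperoxide.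

Step 7
Reactants: 9 α-hydroxy ketone
Product: 10 methoxymethyl ether of 9
Conditions: MeOCH2Cl, i-Pr2NEt, n-Bu4NI (cat.), CH2Cl2, 40 °C
Reagents that add atoms: chloromethyl methyl ether, COCCl
Why: O-alkylation of the tertiary α-ketol with an α-chloro ether; the acetal cannot migrate to a neighbouring alkoxide in step 12, can chelate lithium in step 11, and leaves C6 as the only enolisable carbon.

Step 8
Reactants: 11 propargyl alcohol
Product: 12 tert-butyl(diphenyl)(prop-2-yn-1-yloxy)silane
Conditions: t-BuPh2SiCl, imidazole, CH2Cl2, 0 → 25 °C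
Reagents that add atoms: tert-butyldiphenylsilyl chloride, CC(C)(C)[Si](Cl)(c1ccccc1)c1ccccc1
Why: Silylation of a primary alcohol; this silyl ether is chosen because it should survive the acid of step 13 and be cleaved by fluoride in step 18.

Step 9
Reactants: 12 tert-butyl(diphenyl)(prop-2-yn-1-yloxy)silane
Product: 14 (E)-1-bromo-3-(tert-butyldiphenylsilyloxy)prop-1-ene, via alkenylzirconocene chloride 13 (not isolated)
Conditions: Cp2Zr(H)Cl, THF, 25 °C; then N-bromosuccinimide, 0 °C
Reagents that add atoms: N-bromosuccinimide, BrN1C(=O)CCC1=O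
Why: Hydrozirconation with the Schwartz reagent is a syn addition that places zirconium on the terminal carbon, and bromodemetalation proceeds with retention, which fixes the E geometry.

Step 10
Reactants: 10 methoxymethyl ether ketone; 14 (E)-vinyl bromide
Product: 16 C6-alkenyl ketone (alkenyl cis to isopropenyl), via lithium dienolate 15 (not isolated)
Conditions: Pd2(dba)3 (2.5 mol %), [HP(t-Bu)3]BF4 (10 mol %), LiN(SiMe3)2 (2.3 equiv), toluene, 25 → 50 °C; then AcOH, THF, −78 °C
Reagents that add atoms: none
Why: Palladium-catalysed α-alkenylation of a ketone enolate (enolate cross-coupling of the Buchwald–Hartwig type) at the only enolisable carbon; the β,γ-unsaturated product is held as dienolate 15, and its kinetic α-protonation anti to the isopropenyl group (pseudoaxial because of A1,2 strain with the new C6 substituent) should give the 6,7-cis ketone, which is also the more stable epimer (chair with equatorial alkenyl, C8–O and C10–CH3 and no 1,3-diaxial CH3/OSi contact).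

Step 11
Reactants: 16 C6-alkenyl ketone; 17 ethoxyacetylene
Product: 19 1-(ethoxyethynyl)-2-alkenylcyclohexanol (alkynyl trans to alkenyl), via lithium ethoxyacetylide 18 (not isolated)
Conditions: 17, n-BuLi, THF, −78 °C; then 16, −78 → −30 °C; H2O
Reagents that add atoms: none
Why: 1,2-Addition of a lithium acetylide to a ketone: in the chair of 16 the axial isopropenyl group on C7 blocks the axial trajectory (as the axial methyl does in 3,3,5-trimethylcyclohexanone), so the weakly basic nucleophile, guided by lithium chelation to the axial C10 acetal, should enter equatorially from the opposite face and leave the alkynyl group trans to the C6 alkenyl group, both equatorial, with the C1 hydroxyl axial.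

Step 12
Reactants: 19 1-(ethoxyethynyl)-2-alkenylcyclohexanol
Product: 22 ten-membered (2E,5E)-β-ethoxy enone, via potassium alkoxide 20 (not isolated), via potassium allenolate 21 (not isolated)
Conditions: KH (1.5 equiv), 18-crown-6 (1.5 equiv), THF, 0 → 25 °C; then AcOH, THF, −78 °C
Reagents that add atoms: none
Why: Proposed new method: KH with 18-crown-6 gives the ion-separated tertiary alkoxide 20, whose C1–C6 bond is weakened, and C4 of the alkenyl group bonds to the ynol-ether terminus C3 as C1–C6 breaks in an anionic [3,3] shift to the cyclic allenolate 21, which is protonated at C2 from the ring periphery to the vinylogous ester 22. The closest known reaction is the anionic oxy-Cope ring expansion of 1-alkynyl-2-alkenylcyclohexanols to cyclodeca-2,5-dienones; an ynol ether has not been used as the alkyne partner, but its terminus is the β-carbon of the developing alkoxy ynone and should accept the allylic terminus. The ten-membered ring is not closed end to end: it arises by four-atom ring expansion of the cyclohexane through a chair-like six-centre transition state. The new C4 stereocentre (erased in step 19) is fixed by that chair and the E geometry of the alkenyl group, and the C5=C6 bond should be E because the alkynyl and alkenyl groups are trans-diequatorial, so C4 can reach C3 only from the rotamer that holds C7 anti to C4. The step needs the shift to outrun retro-addition of potassium ethoxyacetylide and needs E selectivity; the first is served by the crown-ether-separated alkoxide at or below 25 °C and by relief of the 1,3-diaxial contact between the alkoxide and the C7 isopropenyl group, the second by the trans arrangement secured in steps 10 and 11. The ethoxy group puts C3 at the oxidation level from which O10 can displace it in step 13.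

Step 13
Reactants: 22 ten-membered β-ethoxy enone
Product: 24 furanone alcohol (free 8-OH), via dihydroxy β-ethoxy enone 23 (not isolated)
Conditions: HCl (2 M in MeOH), 30 °C
Reagents that add atoms: none
Why: Acid-catalysed methanolysis removes the acetal and the secondary silyl ether, and the freed C10 hydroxyl adds to C3 of the O-protonated vinylogous ester (5-exo-trig on its oxocarbenium form) and expels ethanol (addition–elimination, the classical 3(2H)-furanone closure of an α'-hydroxy 1,3-dicarbonyl equivalent); no stereocentre is formed and the primary tert-butyldiphenylsilyl ether should survive.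

Step 14
Reactants: 24 furanone alcohol
Product: 25 8-isobutyrate
Conditions: isobutyric anhydride, DMAP (cat.), pyridine, CH2Cl2, 0 → 25 °C
Reagents that add atoms: isobutyric anhydride, CC(C)C(=O)OC(=O)C(C)C
Why: DMAP-catalysed acylation of the only free hydroxyl, with retention at C8, placed here so that no second secondary alcohol competes later.

Step 15
Reactants: 25 8-isobutyrate
Product: 27 C12 enal, via allylic alcohol 26 (not isolated)
Conditions: SeO2 (0.3 equiv), t-BuOOH (3 equiv), CH2Cl2, 25 °C; then MnO2, CH2Cl2, 25 °C
Reagents that add atoms: selenium dioxide, O=[Se]=O (turned over by tert-butyl hydroperoxide, CC(C)(C)OO)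
Why: Allylic oxidation with SeO2 (ene reaction, then [2,3]-sigmatropic shift) should take place at the methyl group of the 1,1-disubstituted alkene, the allylic position most reactive towards this reagent in 25, and MnO2 converges the allylic alcohol 26 and any aldehyde already formed on enal 27.

Step 16
Reactants: 27 C12 enal
Product: 28 C12 acrylic acid
Conditions: NaClO2, NaH2PO4, 2-methyl-2-butene, t-BuOH/H2O, 0 → 25 °C
Reagents that add atoms: sodium chlorite, [Na+].[O-]Cl=O
Why: Pinnick oxidation of an enal to the acrylic acid; the alkene scavenger removes hypochlorous acid so that the ring alkene is left alone.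

Step 17
Reactants: 28 C12 acrylic acid
Product: 30 hydroxy lactone (6,12-olide with 5-OH), via epoxy acid 29 (not isolated)
Conditions: m-CPBA, CH2Cl2, 0 °C; then camphorsulfonic acid (10 mol %), 25 °C
Reagents that add atoms: 3-chloroperbenzoic acid, OOC(=O)c1cccc(Cl)c1
Why: Prilezhaev epoxidation of the only electron-rich alkene (the strained E C5=C6 bond; acrylic acid and vinylogous ester are inert) on its peripheral face in the conformer that keeps H7 eclipsed with the alkene, then acid-catalysed 5-exo opening of the epoxide by the C12 acid at C6 with inversion: net anti addition across the E alkene should give the 5S carbinol and the 6R cis-fused lactone.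

Step 18
Reactants: 30 hydroxy lactone
Product: 31 5,15-diol
Conditions: HF·pyridine, THF/pyridine, 0 → 25 °C
Reagents that add atoms: none
Why: Fluoride cleavage of the primary silyl ether under buffered, non-basic conditions that leave both esters and the α-methylene lactone intact.

Step 19
Reactants: 31 5,15-diol
Product: 33 CNP0384113.1, via primary mesylate 32 (not isolated)
Conditions: MeSO2Cl (1.1 equiv), Et3N, CH2Cl2, −20 °C; then DBU, 0 → 25 °C
Reagents that add atoms: none
Why: Selective sulfonylation of the primary alcohol over the hindered secondary C5 hydroxyl, then E1cB elimination: C4–H is the vinylogous α-hydrogen of the furanone, so the amidine base removes it and expels mesylate, forming the C4=C15 methylene and erasing the C4 centre.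

**Compound list**

1 | (R)-carvone | CC1=CC[C@H](CC1=O)C(C)=C | starting material
2 | trimethylsilyl dienol ether of carvone (OSiMe3 on C1; C1=C10 and C8=C9) | CC1=C(O[Si](C)(C)C)C[C@H](C(C)=C)C=C1 | intermediate
3 | 8,9-epoxide of 2, oxygen anti to the C7 isopropenyl group (not isolated) | CC1=C(O[Si](C)(C)C)C[C@H](C(C)=C)[C@H]2O[C@@H]12 | intermediate
4 | trans-8-hydroxycarvone (4-hydroxycarvone, OH trans to isopropenyl) | O=C1C[C@H](C(C)=C)[C@@H](O)C=C1C | intermediate
5 | cis-8-(4-nitrobenzoyloxy)carvone (ester oxygen cis to isopropenyl) | O=C1C[C@H](C(C)=C)[C@H](OC(=O)c2ccc(cc2)[N+](=O)[O-])C=C1C | intermediate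
6 | cis-8-hydroxycarvone | O=C1C[C@H](C(C)=C)[C@H](O)C=C1C | intermediate
7 | cis-8-(tert-butyldimethylsilyloxy)carvone | O=C1C[C@H](C(C)=C)[C@H](O[Si](C)(C)C(C)(C)C)C=C1C | intermediate
8 | C10 hydroperoxide of the saturated ketone, OOH trans to O8 and isopropenyl (not isolated) | O=C1C[C@H](C(C)=C)[C@H](O[Si](C)(C)C(C)(C)C)C[C@@]1(C)OO | intermediate
9 | α-hydroxy ketone: cyclohexanone C1 with 10-OH, 10-CH3, 8-OSi(t-Bu)Me2, 7-isopropenyl; CH3, silyloxy and isopropenyl mutually cis, OH trans to them | O=C1C[C@H](C(C)=C)[C@H](O[Si](C)(C)C(C)(C)C)C[C@@]1(C)O | intermediate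
10 | methoxymethyl ether of 9 | O=C1C[C@H](C(C)=C)[C@H](O[Si](C)(C)C(C)(C)C)C[C@@]1(C)OCOC | intermediate
11 | propargyl alcohol | C#CCO | starting material
12 | tert-butyl(diphenyl)(prop-2-yn-1-yloxy)silane | C#CCO[Si](c1ccccc1)(c1ccccc1)C(C)(C)C | intermediate
13 | (E)-3-(tert-butyldiphenylsilyloxy)prop-1-enylzirconocene chloride (not isolated; cyclopentadienyl rings written σ-bonded) | Cl[Zr](/C=C/CO[Si](c1ccccc1)(c1ccccc1)C(C)(C)C)(C1C=CC=C1)C1C=CC=C1 | intermediate
14 | (E)-1-bromo-3-(tert-butyldiphenylsilyloxy)prop-1-ene | Br/C=C/CO[Si](c1ccccc1)(c1ccccc1)C(C)(C)C | intermediate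
15 | lithium dienolate of 16 (C1=C6 enolate conjugated with C5=C4; not isolated) | [Li+].[O-]C1=C(/C=C/CO[Si](c2ccccc2)(c2ccccc2)C(C)(C)C)[C@H](C(C)=C)[C@H](O[Si](C)(C)C(C)(C)C)C[C@@]1(C)OCOC | intermediate
16 | ketone 10 carrying on C6 the (E)-3-(tert-butyldiphenylsilyloxy)prop-1-enyl group, cis to the C7 isopropenyl group | O=C1[C@H](/C=C/CO[Si](c2ccccc2)(c2ccccc2)C(C)(C)C)[C@H](C(C)=C)[C@H](O[Si](C)(C)C(C)(C)C)C[C@@]1(C)OCOC | intermediate
17 | ethoxyacetylene | C#COCC | starting material
18 | lithium ethoxyacetylide (not isolated) | [Li+].[C-]#COCC | intermediate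
19 | ring-expansion substrate: C1 carbinol of 16, ethoxyethynyl trans to the C6 alkenyl group, hydroxyl cis to it | CCOC#C[C@@]1(O)[C@H](/C=C/CO[Si](c2ccccc2)(c2ccccc2)C(C)(C)C)[C@H](C(C)=C)[C@H](O[Si](C)(C)C(C)(C)C)C[C@@]1(C)OCOC | intermediate
20 | potassium alkoxide of 19 (not isolated) | [K+].CCOC#C[C@@]1([O-])[C@H](/C=C/CO[Si](c2ccccc2)(c2ccccc2)C(C)(C)C)[C@H](C(C)=C)[C@H](O[Si](C)(C)C(C)(C)C)C[C@@]1(C)OCOC | intermediate
21 | potassium allenolate of the ten-membered ring, C1(O−)=C2=C3(OEt) (not isolated; allene axis not specified) | [K+].[O-]C1=C=C(OCC)[C@H](CO[Si](c2ccccc2)(c2ccccc2)C(C)(C)C)/C=C/[C@H](C(C)=C)[C@H](O[Si](C)(C)C(C)(C)C)C[C@@]1(C)OCOC | intermediate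
22 | ten-membered (2E,5E)-3-ethoxycyclodeca-2,5-dien-1-one with 4-CH2OSiPh2(t-Bu), 7-isopropenyl, 8-OSi(t-Bu)Me2, 10-CH3 and 10-OCH2OCH3 | O=C1/C=C(/OCC)[C@H](CO[Si](c2ccccc2)(c2ccccc2)C(C)(C)C)/C=C/[C@H](C(C)=C)[C@H](O[Si](C)(C)C(C)(C)C)C[C@@]1(C)OCOC | intermediate
23 | 8,10-diol of 22 (not isolated) | O=C1/C=C(/OCC)[C@H](CO[Si](c2ccccc2)(c2ccccc2)C(C)(C)C)/C=C/[C@H](C(C)=C)[C@H](O)C[C@@]1(C)O | intermediate
24 | furanone alcohol: O10–C3 bridged 3(2H)-furanone, free 8-OH, E C5=C6, 15-OSiPh2(t-Bu) | O=C1C=C2[C@H](CO[Si](c3ccccc3)(c3ccccc3)C(C)(C)C)/C=C/[C@H](C(C)=C)[C@H](O)C[C@@]1(C)O2 | intermediate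
25 | 8-isobutyrate of 24 | O=C1C=C2[C@H](CO[Si](c3ccccc3)(c3ccccc3)C(C)(C)C)/C=C/[C@H](C(C)=C)[C@H](OC(=O)C(C)C)C[C@@]1(C)O2 | intermediate
26 | C12 allylic alcohol of 25 (not isolated) | O=C1C=C2[C@H](CO[Si](c3ccccc3)(c3ccccc3)C(C)(C)C)/C=C/[C@H](C(CO)=C)[C@H](OC(=O)C(C)C)C[C@@]1(C)O2 | intermediate
27 | C12 enal | O=C1C=C2[C@H](CO[Si](c3ccccc3)(c3ccccc3)C(C)(C)C)/C=C/[C@H](C(C=O)=C)[C@H](OC(=O)C(C)C)C[C@@]1(C)O2 | intermediate
28 | C12 acrylic acid | O=C1C=C2[C@H](CO[Si](c3ccccc3)(c3ccccc3)C(C)(C)C)/C=C/[C@H](C(C(=O)O)=C)[C@H](OC(=O)C(C)C)C[C@@]1(C)O2 | intermediate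
29 | 5,6-trans-epoxy acid (not isolated) | O=C1C=C2[C@H](CO[Si](c3ccccc3)(c3ccccc3)C(C)(C)C)[C@@H]3O[C@H]3[C@H](C(C(=O)O)=C)[C@H](OC(=O)C(C)C)C[C@@]1(C)O2 | intermediate
30 | hydroxy lactone: 6,12-olide, 5-OH, C4 still bearing CH2OSiPh2(t-Bu) | C=C1C(=O)O[C@@H]2[C@H]1[C@H](OC(=O)C(C)C)C[C@@]1(C)OC(=CC1=O)[C@H](CO[Si](c3ccccc3)(c3ccccc3)C(C)(C)C)[C@@H]2O | intermediate
31 | 5,15-diol lactone | C=C1C(=O)O[C@@H]2[C@H]1[C@H](OC(=O)C(C)C)C[C@@]1(C)OC(=CC1=O)[C@H](CO)[C@@H]2O | intermediate
32 | 15-methanesulfonate of 31 (not isolated) | C=C1C(=O)O[C@@H]2[C@H]1[C@H](OC(=O)C(C)C)C[C@@]1(C)OC(=CC1=O)[C@H](COS(C)(=O)=O)[C@@H]2O | intermediate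
33 | CNP0384113.1 | C=C1C(=O)O[C@@H]2[C@H]1[C@H](OC(=O)C(C)C)C[C@@]1(C)OC(=CC1=O)C(=C)[C@@H]2O | target

**Step count and risks**

Total: 19 steps. Longest linear sequence: 17 steps from (R)-carvone (steps 1–7 and 10–19); steps 8–9 make the vinyl bromide.

Steps most likely to fail:

1. Step 12 (ring expansion). What may go wrong: the alkoxide fragments back to the ketone and potassium ethoxyacetylide faster than it rearranges, or the electron-rich ynol ether reacts too slowly, so that only retro-addition and decomposition are seen. The fallback uses the documented ethynyl variant and adjusts the oxidation level afterwards. It sets out from 16.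
   - HC≡CMgBr (THF, 0 °C, same facial course as step 11) should give the ethynyl carbinol F1.
   - KH/18-crown-6 effects the known anionic oxy-Cope ring expansion of a 1-ethynyl-2-alkenylcyclohexanol to the (2Z,5E)-cyclodecadienone F2.
   - HCl in MeOH removes the acetal and the secondary silyl ether, and the freed O10 adds to C3 of the protonated enone (acid-catalysed intramolecular oxa-Michael addition) to give the bridged dihydrofuranone F3 (either C3 epimer serves).
   - Saegusa–Ito dehydrogenation (Me3SiOTf/Et3N, then Pd(OAc)2 in MeCN, acidic work-up to free O8) introduces the C2=C3 bond and returns to the route at 24.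

2. Step 17 (epoxidation and lactonisation). What may go wrong: oxygen is delivered to the other face of the E alkene, because the ring conformation rather than a neighbouring centre decides which face is exposed; after lactonisation this would give the 5,6-bis-epimer. The fallback moves stereocontrol from the substrate to the reagent. It sets out from 28, which is epoxidised as its carboxylate with the chiral dioxirane made from a fructose-derived ketone and Oxone (Shi epoxidation; buffered at about pH 10, MeCN/dimethoxymethane/H2O, 0 °C). The ketone enantiomer is chosen to match the required face of this trans-disubstituted alkene. Acidification gives epoxy acid 29, which lactonises as before, and the route is rejoined at 30 (no compound outside the list, F0).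

3. Step 10 (α-alkenylation). What may go wrong: slow carbon–carbon reductive elimination at C6, which is flanked by the axial isopropenyl group, or base-mediated migration of the new alkene into conjugation with the ketone. The fallback reverses the polarity. It sets out from 10.
   - LiN(SiMe3)2/Me3SiCl gives the silyl enol ether F4.
   - N-Bromosuccinimide converts it into the 6-bromo ketone F5 (C6 epimers).
   - This secondary α-bromo ketone is coupled with alkenylzirconocene 13 (made from 12 as in step 9, without bromination) under nickel catalysis (NiCl2(dme), bipyridine-type ligand, DME, 25 °C). The coupling is base-free and stereoconvergent at C6; brief Et3N equilibration should then give the 6,7-cis ketone, rejoining the route at 16.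

**Further compounds**

F1 | step 12 | 1-ethynyl carbinol of 16 (ethynyl trans to the C6 alkenyl group) | C#C[C@@]1(O)[C@H](/C=C/CO[Si](c2ccccc2)(c2ccccc2)C(C)(C)C)[C@H](C(C)=C)[C@H](O[Si](C)(C)C(C)(C)C)C[C@@]1(C)OCOC
F2 | step 12 | (2Z,5E)-cyclodeca-2,5-dien-1-one (22 without the ethoxy group) | O=C1/C=C\[C@H](CO[Si](c2ccccc2)(c2ccccc2)C(C)(C)C)/C=C/[C@H](C(C)=C)[C@H](O[Si](C)(C)C(C)(C)C)C[C@@]1(C)OCOC
F3 | step 12 | O10–C3 bridged dihydrofuran-3(2H)-one with free 8-OH (C3 epimers, centre not specified) | O=C1CC2[C@H](CO[Si](c3ccccc3)(c3ccccc3)C(C)(C)C)/C=C/[C@H](C(C)=C)[C@H](O)C[C@@]1(C)O2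
F4 | step 10 | trimethylsilyl enol ether (C1=C6) of 10 | C[Si](C)(C)OC1=C[C@H](C(C)=C)[C@H](O[Si](C)(C)C(C)(C)C)C[C@@]1(C)OCOC
F5 | step 10 | 6-bromo ketone from 10 (C6 epimers, centre not specified) | O=C1C(Br)[C@H](C(C)=C)[C@H](O[Si](C)(C)C(C)(C)C)C[C@@]1(C)OCOC
F0 | step 17 | none | none
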